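## Retrosynthetic overview

1. Target 23 comes from its hepta(methoxymethyl) ether 22, made by Claisen–Schmidt condensation on the ring B acetyl group of cyclohexene 20.
2. Ring D is labelled C1(Me)=C2H–C3H(ring B)–C4H(CO–ring A)–C5H(ring C)–C6H2. Its C5–C6 bond joins the electron-rich ring C benzylic carbon to an allylic CH2, so ring D is opened to the all-trans cyclobutane 19 (ring C2–C3–C4–C5, isopropenyl C1(Me)=C6H2 on C2); one-electron oxidation of ring C shifts C5 from C2 to C6.
3. 19 comes from cyclobutane acid 17 by decarboxylative alkenylation at C2; the four-membered ring comes from pyrrolidine 15 by nitrogen deletion, which forms C2–C5.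
4. 15 comes from an asymmetric [3+2] cycloaddition of the ring C imino ester 14 with the ring A/ring B enone 10, which sets C3 and C4. A triplet [2+2] of a chalcone with a styrene is not used, because it would join the two aryl-bearing carbons, whereas 19 needs them 1,3 to each other.
5. Order of ring formation: pyrrolidine (temporary), cyclobutane, ring D.

Key step: step 13

Remark on the chemistry (assumption): the cycloaddition of step 9 is taken to be exo-selective. An endo adduct would differ only at C2 and C5, and both centres lose their configuration in steps 12 and 13, so it could be carried through as well.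

## Route

Step 1
Reactants: 1 2,4-dihydroxyacetophenone; 2 1-bromo-3-methylbut-2-ene
Product: 3 1-[2,4-dihydroxy-3-(3-methylbut-2-enyl)phenyl]ethanone
Conditions: KOH (10% aq), 0 °C to rt
Reagents that add atoms: none
Why: C-alkylation of the ambident resorcinol phenolate by SN2 attack on the allylic bromide should occur at C3, the carbon between the two oxygens; O-prenylated and doubly prenylated material would be removed by chromatography.

Step 2
Reactants: 3 1-[2,4-dihydroxy-3-(3-methylbut-2-enyl)phenyl]ethanone
Product: 4 1-[2,4-bis(methoxymethoxy)-3-(3-methylbut-2-enyl)phenyl]ethanone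
Conditions: NaH, MOMCl, DMF, 0 °C to rt
Reagents that add atoms: chloromethyl methyl ether, COCCl
Why: Williamson-type methoxymethylation of both phenoxides; NaH is used because the 2-hydroxyl is chelated to the ketone.

Step 3
Reactants: 4 1-[2,4-bis(methoxymethoxy)-3-(3-methylbut-2-enyl)phenyl]ethanone
Product: 6 trimethyl{3-oxo-3-[2,4-bis(methoxymethoxy)-3-(3-methylbut-2-enyl)phenyl]propyl}ammonium iodide, via Mannich base 5 (not isolated)
Conditions: LiN(SiMe3)2, THF, −78 °C; CH2=NMe2 iodide, −78 to 0 °C; then MeI, rt
Reagents that add atoms: dimethylmethyleneammonium iodide, C=[N+](C)C.[I-]; iodomethane, CI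
Why: Mannich aminomethylation of the lithium enolate of the methyl ketone followed by N-methylation (Menshutkin reaction) should give a bench-stable quaternary salt that serves as a latent aryl vinyl ketone.

Step 4
Reactants: 1 2,4-dihydroxyacetophenone
Product: 7 1-(2,4-dihydroxy-3-iodophenyl)ethanone
Conditions: I2, HIO3, EtOH/H2O, rt
Reagents that add atoms: iodine, II; iodic acid, OI(=O)=O
Why: Electrophilic aromatic iodination at the doubly activated position between the two hydroxyl groups, with iodic acid recycling the iodide so that only water is formed.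

Step 5
Reactants: 7 1-(2,4-dihydroxy-3-iodophenyl)ethanone
Product: 8 1-[3-iodo-2,4-bis(methoxymethoxy)phenyl]ethanone
Conditions: NaH, MOMCl, DMF, 0 °C to rt
Reagents that add atoms: chloromethyl methyl ether, COCCl
Why: Williamson-type methoxymethylation of both phenoxides, as in step 2.

Step 6
Reactants: 6 trimethyl{3-oxo-3-[2,4-bis(methoxymethoxy)-3-(3-methylbut-2-enyl)phenyl]propyl}ammonium iodide; 8 1-[3-iodo-2,4-bis(methoxymethoxy)phenyl]ethanone
Product: 10 (E)-3-[3-acetyl-2,6-bis(methoxymethoxy)phenyl]-1-[2,4-bis(methoxymethoxy)-3-(3-methylbut-2-enyl)phenyl]prop-2-en-1-one, via aryl vinyl ketone 9 (not isolated)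
Conditions: Pd(OAc)2 (5 mol%), Bu4NCl, NaHCO3, DMF, 80 °C
Reagents that add atoms: none
Why: Base-induced Hofmann-type (E1cB) loss of trimethylamine releases enone 9 in low concentration, and its Mizoroki–Heck arylation by the aryl iodide with syn β-hydride elimination should give the E enone.

Step 7
Reactants: 11 2,4-dihydroxybenzaldehyde
Product: 12 2,4-bis(methoxymethoxy)benzaldehyde
Conditions: NaH, MOMCl, DMF, 0 °C to rt
Reagents that add atoms: chloromethyl methyl ether, COCCl
Why: Williamson-type methoxymethylation of both phenoxides.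

Step 8
Reactants: 12 2,4-bis(methoxymethoxy)benzaldehyde; 13 glycine allyl ester hydrochloride
Product: 14 allyl N-[(E)-2,4-bis(methoxymethoxy)benzylidene]glycinate
Conditions: Et3N, MgSO4, CH2Cl2, rt
Reagents that add atoms: none
Why: Imine condensation of the aldehyde with the liberated amino ester, driven by removal of water, should give the E aldimine, which is used crude.

Step 9
Reactants: 10 (E)-3-[3-acetyl-2,6-bis(methoxymethoxy)phenyl]-1-[2,4-bis(methoxymethoxy)-3-(3-methylbut-2-enyl)phenyl]prop-2-en-1-one; 14 allyl N-[(E)-2,4-bis(methoxymethoxy)benzylidene]glycinate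
Product: 15 allyl 3-[3-acetyl-2,6-bis(methoxymethoxy)phenyl]-4-[2,4-bis(methoxymethoxy)-3-(3-methylbut-2-enyl)benzoyl]-5-[2,4-bis(methoxymethoxy)phenyl]pyrrolidine-2-carboxylate (pyrrolidine positions 2 to 5 are the later C2 to C5; ester and both aryl groups on one face and the aroyl group on the other; absolute configuration as in the SMILES)
Conditions: Cu(CH3CN)4PF6 (5 mol%), (S)-DTBM-Segphos (5.5 mol%; the ligand enantiomer is matched to the required series), Et3N (15 mol%), THF, −20 °C
Reagents that add atoms: none
Why: Catalytic asymmetric 1,3-dipolar cycloaddition of the N,O-chelated copper azomethine ylide: its α-carbon (C2) adds to the enone β-carbon C3 and the enolate carbon C4 closes on the imine carbon C5, so the E alkene fixes C3/C4 trans, the W-shaped ylide fixes C2/C5 cis, the chiral bisphosphine selects the enone face (absolute configuration at C3 and C4) and exo approach puts the aroyl group trans to ring C.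

Step 10
Reactants: 15 the pyrrolidine of step 9
Product: 16 allyl 2-[3-acetyl-2,6-bis(methoxymethoxy)phenyl]-3-[2,4-bis(methoxymethoxy)-3-(3-methylbut-2-enyl)benzoyl]-4-[2,4-bis(methoxymethoxy)phenyl]cyclobutane-1-carboxylate (ring atoms are C2 ester, C3 ring B aryl, C4 aroyl, C5 ring C aryl; ester and both aryl groups on one face and the aroyl group on the other)
Conditions: N-(benzyloxy)-N-(pivaloyloxy)-4-(trifluoromethyl)benzamide (1.5 equiv), THF, 45 °C
Reagents that add atoms: none
Why: Nitrogen deletion of a secondary amine: N-amination by the anomeric amide gives an isodiazene that loses N2, and the ester- and aryl-stabilised 1,4-diradical should collapse to the C2–C5 bond faster than bond rotation (ring contraction of a pyrrolidine to a cyclobutane with retention), leaving C3 and C4 untouched.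

Step 11
Reactants: 16 the cyclobutane allyl ester of step 10
Product: 17 2-[3-acetyl-2,6-bis(methoxymethoxy)phenyl]-3-[2,4-bis(methoxymethoxy)-3-(3-methylbut-2-enyl)benzoyl]-4-[2,4-bis(methoxymethoxy)phenyl]cyclobutane-1-carboxylic acid (same configuration as 16)
Conditions: Pd(PPh3)4 (5 mol%), morpholine, THF, rt; citric acid work-up
Reagents that add atoms: none
Why: Tsuji–Trost deallylation by zerovalent palladium with morpholine as allyl acceptor is neutral, so the epimerisable C4 ketone centre, the methoxymethyl ethers and the prenyl group should survive.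

Step 12
Reactants: 17 the cyclobutane acid of step 11
Product: 19 all-trans [2,4-bis(methoxymethoxy)-3-(3-methylbut-2-enyl)phenyl]{2-[3-acetyl-2,6-bis(methoxymethoxy)phenyl]-4-[2,4-bis(methoxymethoxy)phenyl]-3-(prop-1-en-2-yl)cyclobutyl}methanone, via N-hydroxyphthalimide ester 18 (not isolated)
Conditions: N-hydroxyphthalimide, iPrN=C=NiPr, DMAP (cat.), CH2Cl2, rt; telescoped after filtration; Ni(acac)2 (10 mol%), 2,2′-bipyridine (10 mol%), isopropenylzinc chloride (2 equiv), THF/DMF, rt
Reagents that add atoms: isopropenylzinc chloride, C=C(C)[Zn]Cl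
Why: Nickel-catalysed decarboxylative alkenylation of a redox-active ester: electron transfer to 18 releases CO2 and a cyclobutyl radical at C2, which should couple with the isopropenyl group on the face anti to the two flanking cis aryl groups and so give the all-trans isomer, while the ketones tolerate the organozinc reagent.

Step 13
Reactants: 19 the all-trans vinylcyclobutane of step 12
Product: 20 (3S,4S,5R; ring D labels) [2,4-bis(methoxymethoxy)-3-(3-methylbut-2-enyl)phenyl]{C4 of the 1-methylcyclohexene ring D carrying the 3-acetyl-2,6-bis(methoxymethoxy)phenyl group at C3 and the 2,4-bis(methoxymethoxy)phenyl group at C5}methanone, all-trans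
Conditions: 2,4,6-tris(4-methoxyphenyl)pyrylium tetrafluoroborate (5 mol%), 2,6-di-tert-butylpyridine (10 mol%), degassed CH2Cl2, 450 nm LEDs, −20 °C
Reagents that add atoms: none
Why: Electron transfer from ring C (the only arene without a carbonyl group, hence the most easily oxidised) to the excited pyrylium gives an arene radical cation in which the strained benzylic C2–C5 bond breaks to a ring C stabilised cation at C5 and an allyl radical over C2–C1–C6; C5 then bonds to C6, and back electron transfer from the pyranyl radical (or from another molecule of 19 in a chain) releases neutral 20. This is the hole-catalysed vinylcyclobutane-to-cyclohexene rearrangement (a formal 1,3-shift), the event that converts cyclobutane adducts into cyclohexenes in radical-cation Diels–Alder reactions. Ring D closes by six-membered (6-endo) attack of the C5 cation on the CH2 terminus C6 of the allyl radical in its cisoid geometry. C5 is the only new stereocentre: it is planar in the intermediate and should reclose through a chair-like transition state with ring C equatorial, trans to the C4 aroyl group, while C3 and C4 are never broken and the configurations of C2 and C5 in 19 are erased. The step needs cleavage of C2–C5 rather than C4–C5 (allyl radical is better stabilised than the α-keto radical), reclosure at C6 rather than C2 (release of about 26 kcal/mol of ring strain makes the cyclohexene the sink), and no cycloreversion or acid-induced ring expansion of the donor–acceptor cyclobutane; low temperature, the absence of Lewis acids and the hindered base are meant to secure these.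

Step 14
Reactants: 20 the cyclohexene of step 13; 21 4-(methoxymethoxy)benzaldehyde
Product: 22 hepta(methoxymethyl) ether of the target, with the ring B (E)-3-[4-(methoxymethoxy)phenyl]prop-2-enoyl group (3S,4S,5R)
Conditions: KOH, EtOH, rt
Reagents that add atoms: none
Why: Claisen–Schmidt condensation: only the ring B acetyl group has an enolisable methyl and the aldehyde has none, E1cB dehydration gives the E enone, and the C4 methine can only equilibrate towards the all-trans arrangement it already has.

Step 15
Reactants: 22 the hepta(methoxymethyl) ether of step 14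
Product: 23 target CNP0283121.2 (3S,4S,5R; ring D labels)
Conditions: 3 M HCl, MeOH, rt to 40 °C
Reagents that add atoms: none
Why: Acid-catalysed acetal cleavage (transacetalisation to dimethoxymethane) should remove all seven methoxymethyl ethers under conditions mild enough to spare the prenyl group and the 2′-hydroxychalcone.

## Compound list

1 | 2,4-dihydroxyacetophenone | CC(=O)c1ccc(O)cc1O | starting material
2 | 1-bromo-3-methylbut-2-ene | CC(C)=CCBr | starting material
3 | 1-[2,4-dihydroxy-3-(3-methylbut-2-enyl)phenyl]ethanone | CC(=O)c1ccc(O)c(CC=C(C)C)c1O | intermediate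
4 | 1-[2,4-bis(methoxymethoxy)-3-(3-methylbut-2-enyl)phenyl]ethanone | CC(=O)c1ccc(OCOC)c(CC=C(C)C)c1OCOC | intermediate
5 | Mannich base, 3-(dimethylamino)-1-[2,4-bis(methoxymethoxy)-3-(3-methylbut-2-enyl)phenyl]propan-1-one | CN(C)CCC(=O)c1ccc(OCOC)c(CC=C(C)C)c1OCOC | intermediate
6 | trimethyl{3-oxo-3-[2,4-bis(methoxymethoxy)-3-(3-methylbut-2-enyl)phenyl]propyl}ammonium iodide | C[N+](C)(C)CCC(=O)c1ccc(OCOC)c(CC=C(C)C)c1OCOC.[I-] | intermediate
7 | 1-(2,4-dihydroxy-3-iodophenyl)ethanone | CC(=O)c1ccc(O)c(I)c1O | intermediate
8 | 1-[3-iodo-2,4-bis(methoxymethoxy)phenyl]ethanone | CC(=O)c1ccc(OCOC)c(I)c1OCOC | intermediate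
9 | aryl vinyl ketone, 1-[2,4-bis(methoxymethoxy)-3-(3-methylbut-2-enyl)phenyl]prop-2-en-1-one | C=CC(=O)c1ccc(OCOC)c(CC=C(C)C)c1OCOC | intermediate
10 | ring A/ring B enone, (E)-3-[3-acetyl-2,6-bis(methoxymethoxy)phenyl]-1-[2,4-bis(methoxymethoxy)-3-(3-methylbut-2-enyl)phenyl]prop-2-en-1-one | CC(=O)c1ccc(OCOC)c(/C=C/C(=O)c2ccc(OCOC)c(CC=C(C)C)c2OCOC)c1OCOC | intermediate
11 | 2,4-dihydroxybenzaldehyde | O=Cc1ccc(O)cc1O | starting material
12 | 2,4-bis(methoxymethoxy)benzaldehyde | COCOc1ccc(C=O)c(OCOC)c1 | intermediate
13 | glycine allyl ester hydrochloride | Cl.NCC(=O)OCC=C | starting material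
14 | allyl N-[(E)-2,4-bis(methoxymethoxy)benzylidene]glycinate | C=CCOC(=O)C/N=C/c1ccc(OCOC)cc1OCOC | intermediate
15 | exo pyrrolidine (2-ester, 3-ring B aryl and 5-ring C aryl cis; 4-aroyl trans to both aryl groups) | CC(C)=CCc1c(OCOC)ccc(C(=O)[C@@H]2[C@@H](c3c(OCOC)ccc(C(C)=O)c3OCOC)[C@@H](C(=O)OCC=C)N[C@H]2c2ccc(OCOC)cc2OCOC)c1OCOC | intermediate
16 | cyclobutane allyl ester (C2 ester, C3 ring B aryl, C5 ring C aryl cis; C4 aroyl trans to both aryl groups) | CC(C)=CCc1c(OCOC)ccc(C(=O)[C@@H]2[C@@H](c3c(OCOC)ccc(C(C)=O)c3OCOC)[C@@H](C(=O)OCC=C)[C@H]2c2ccc(OCOC)cc2OCOC)c1OCOC | intermediate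
17 | cyclobutane carboxylic acid (configuration as 16) | CC(C)=CCc1c(OCOC)ccc(C(=O)[C@@H]2[C@@H](c3c(OCOC)ccc(C(C)=O)c3OCOC)[C@@H](C(=O)O)[C@H]2c2ccc(OCOC)cc2OCOC)c1OCOC | intermediate
18 | N-hydroxyphthalimide ester of 17 | CC(C)=CCc1c(OCOC)ccc(C(=O)[C@@H]2[C@@H](c3c(OCOC)ccc(C(C)=O)c3OCOC)[C@@H](C(=O)ON4C(=O)c5ccccc5C4=O)[C@H]2c2ccc(OCOC)cc2OCOC)c1OCOC | intermediate
19 | all-trans 1-(ring A aroyl)-2-(ring B aryl)-3-isopropenyl-4-(ring C aryl)cyclobutane, hexakis(methoxymethyl) ether (key-step precursor) | CC(C)=CCc1c(OCOC)ccc(C(=O)[C@@H]2[C@@H](c3c(OCOC)ccc(C(C)=O)c3OCOC)[C@H](C(C)=C)[C@H]2c2ccc(OCOC)cc2OCOC)c1OCOC | intermediate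
20 | all-trans cyclohexene with ring B acetyl, hexakis(methoxymethyl) ether (3S,4S,5R) | CC(C)=CCc1c(OCOC)ccc(C(=O)[C@@H]2[C@@H](c3c(OCOC)ccc(C(C)=O)c3OCOC)C=C(C)C[C@H]2c2ccc(OCOC)cc2OCOC)c1OCOC | intermediate
21 | 4-(methoxymethoxy)benzaldehyde | COCOc1ccc(C=O)cc1 | starting material
22 | hepta(methoxymethyl) ether of the target (3S,4S,5R) | CC(C)=CCc1c(OCOC)ccc(C(=O)[C@@H]2[C@@H](c3c(OCOC)ccc(C(=O)/C=C/c4ccc(OCOC)cc4)c3OCOC)C=C(C)C[C@H]2c2ccc(OCOC)cc2OCOC)c1OCOC | intermediate
23 | CNP0283121.2 (3S,4S,5R) | CC(C)=CCc1c(O)ccc(C(=O)[C@@H]2[C@@H](c3c(O)ccc(C(=O)/C=C/c4ccc(O)cc4)c3O)C=C(C)C[C@H]2c2ccc(O)cc2O)c1O | target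

## Step count and risks

Total step count: 15. Longest linear sequence: 11 steps (steps 1, 2, 3, 6, 9, 10, 11, 12, 13, 14, 15).

Steps most likely to fail:

1. Step 10 (nitrogen deletion). The 1,4-diradical may fragment across C3–C4 into two alkenes instead of closing, or N-amination of the hindered amine may be slow. Fallback: starting from 15, electrophilic N-amination with O-(diphenylphosphinyl)hydroxylamine would give the N-aminopyrrolidine F1. Oxidation of this 1,1-disubstituted hydrazine with PhI(OAc)2 in CH2Cl2 at −40 °C would generate the isodiazene at low temperature, where recombination of the diradical is favoured over fragmentation. Loss of N2 returns to the route at 16.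

2. Step 9 (cycloaddition). Addition to the enone β-carbon, which is shielded by the two ortho methoxymethoxy groups of ring B, may be slow, and facial or exo selectivity may be poor. Fallback: starting from 10 and 14, a stepwise sequence replaces the concerted metal-catalysed reaction. Phase-transfer Michael addition of 14 to 10 under a cinchona-derived quaternary ammonium catalyst (Cs2CO3, toluene, −40 °C) would give the open-chain adduct F2 with C3 set by the catalyst. Ring closure by intramolecular Mannich reaction of the ketone enolate onto the aldimine (AgOAc, Et3N) returns to the route at 15, with C3/C4 trans under thermodynamic control.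

3. Step 13 (key step). Back electron transfer may outrun bond cleavage, the ring-opened radical cation may fragment to chalcone and diene, or C5 may close with ring C cis to the aroyl group. Fallback: starting from 19, the neutral thermal vinylcyclobutane-to-cyclohexene rearrangement in degassed 1,2-dichlorobenzene at 160–180 °C would proceed through the benzyl/allyl 1,4-diradical instead of the radical cation. C3 and C4 are again untouched, and the sequence returns to the route at 20 without any new compound.

Further compounds
F1 | step 10 | N-aminopyrrolidine derived from 15 (allyl 1-amino-3-[3-acetyl-2,6-bis(methoxymethoxy)phenyl]-4-[2,4-bis(methoxymethoxy)-3-(3-methylbut-2-enyl)benzoyl]-5-[2,4-bis(methoxymethoxy)phenyl]pyrrolidine-2-carboxylate) | CC(C)=CCc1c(OCOC)ccc(C(=O)[C@@H]2[C@@H](c3c(OCOC)ccc(C(C)=O)c3OCOC)[C@@H](C(=O)OCC=C)N(N)[C@H]2c2ccc(OCOC)cc2OCOC)c1OCOC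
F2 | step 9 | Michael adduct, allyl 2-{[(E)-2,4-bis(methoxymethoxy)benzylidene]amino}-3-[3-acetyl-2,6-bis(methoxymethoxy)phenyl]-5-oxo-5-[2,4-bis(methoxymethoxy)-3-(3-methylbut-2-enyl)phenyl]pentanoate | CC(C)=CCc1c(OCOC)ccc(C(=O)C[C@@H](c3c(OCOC)ccc(C(C)=O)c3OCOC)C(/N=C/c2ccc(OCOC)cc2OCOC)C(=O)OCC=C)c1OCOC
F0 | step 13 | none | none
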